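**Retrosynthetic overview**
1. The strategy rests on ring C: C-4 is an aryl ketone carbon on ring A bonded directly to C-3, which carries ring B and the C-2 carbon attached to O-1. After formal hydration of C-2=C-3, the C-3–C-4 bond is therefore a benzoin (α-ketol) bond.
2. C-2=C-3 comes from dehydration of a 3-hydroxychroman-4-one. C-3–C-4 comes from a carbene-catalysed intramolecular benzoin of a ring A aldehyde onto a ring B aryl ketone tethered through O-1–C-2.
3. O-1–C-2 comes from alkylation of 2-hydroxy-4-(methoxymethoxy)benzaldehyde with a ring B chloromethyl ketone.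
4. The ring B ketone comes from pyrogallol acetonide: O-prenylation and Claisen rearrangement (1,1-dimethylallyl at C-5'), O-methylation (C-4'), then ortho-lithiation and chloroacetylation at C-1'.
5. Ring order: rings A and B are bought as benzenes; the dioxole protecting ring is made in step 1; ring C is closed in step 8 and aromatised in step 9; protecting groups are removed in step 10.

Key step: step 8

Remark on the chemistry: isoflavone numbering is used (ring A is the benzo ring with 7-OH, ring C is the pyranone O-1/C-2/C-3/C-4, ring B is the C-3 aryl group C-1' to C-6'). The target has no stereocentre; the carbinol centre made in step 8 is racemic and is removed in step 9.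

**Route**

Step 1
Reactants: 1 pyrogallol
Product: 2 2,2-dimethyl-1,3-benzodioxol-4-ol
Conditions: 2,2-dimethoxypropane, p-TsOH (cat.), toluene, reflux, methanol removed over 4 Å molecular sieves
Reagents that add atoms: 2,2-dimethoxypropane, COC(C)(C)OC
Why: Acid-catalysed transketalisation closes the five-membered isopropylidene ketal on two adjacent hydroxyls, and by symmetry either adjacent pair gives the same mono-phenol.

Step 2
Reactants: 2 2,2-dimethyl-1,3-benzodioxol-4-ol; 3 1-bromo-3-methylbut-2-ene
Product: 4 2,2-dimethyl-4-[(3-methylbut-2-en-1-yl)oxy]-1,3-benzodioxole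
Conditions: K2CO3, acetone, reflux
Reagents that add atoms: none
Why: Williamson ether synthesis, in which the phenoxide displaces the primary allylic bromide by SN2 at oxygen under carbonate in acetone.

Step 3
Reactants: 4 2,2-dimethyl-4-[(3-methylbut-2-en-1-yl)oxy]-1,3-benzodioxole
Product: 6 2,2-dimethyl-5-(2-methylbut-3-en-2-yl)-1,3-benzodioxol-4-ol, via ortho-dienone 5 (not isolated)
Conditions: N,N-diethylaniline, 190 °C, argon
Reagents that add atoms: none
Why: Aromatic Claisen rearrangement, in which the [3,3] shift with allyl inversion delivers the dimethyl-substituted terminus to C-5, the only ortho carbon bearing hydrogen, and the dienone tautomerises to the phenol while the amine solvent holds back acid-catalysed follow-up reactions.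

Step 4
Reactants: 6 2,2-dimethyl-5-(2-methylbut-3-en-2-yl)-1,3-benzodioxol-4-ol
Product: 7 4-methoxy-2,2-dimethyl-5-(2-methylbut-3-en-2-yl)-1,3-benzodioxole
Conditions: MeI, K2CO3, DMF, rt to 40 °C
Reagents that add atoms: iodomethane, CI
Why: Williamson O-methylation of the phenoxide in a dipolar aprotic solvent, which should overcome the moderate hindrance from the neighbouring tertiary alkyl group.

Step 5
Reactants: 7 4-methoxy-2,2-dimethyl-5-(2-methylbut-3-en-2-yl)-1,3-benzodioxole; 8 2-chloro-N-methoxy-N-methylacetamide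
Product: 11 2-chloro-1-[7-methoxy-2,2-dimethyl-6-(2-methylbut-3-en-2-yl)-1,3-benzodioxol-4-yl]ethan-1-one, via aryllithium 9 (not isolated), via lithium tetrahedral adduct 10 (not isolated)
Conditions: s-BuLi, TMEDA, THF, −78 to −40 °C; then 8, −78 °C; then 1 M HCl (aq), 0 °C
Reagents that add atoms: none
Why: Directed ortho-metalation at C-7, the only ring C–H next to an oxygen (the dioxole O-1), followed by Weinreb amide acylation, in which the chelated tetrahedral adduct survives until the quench so that over-addition is blocked and the low temperature spares the C–Cl bond.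

Step 6
Reactants: 12 2,4-dihydroxybenzaldehyde
Product: 13 2-hydroxy-4-(methoxymethoxy)benzaldehyde
Conditions: MOMCl (1.05 equiv), K2CO3, acetone, 0 °C to rt
Reagents that add atoms: chloromethyl methyl ether, COCCl
Why: Selective acetal ether formation at the 4-hydroxyl, which is the more acidic and freely available phenol, whereas the 2-hydroxyl is held in a hydrogen bond to the aldehyde.

Step 7
Reactants: 11 2-chloro-1-[7-methoxy-2,2-dimethyl-6-(2-methylbut-3-en-2-yl)-1,3-benzodioxol-4-yl]ethan-1-one; 13 2-hydroxy-4-(methoxymethoxy)benzaldehyde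
Product: 14 2-{2-[7-methoxy-2,2-dimethyl-6-(2-methylbut-3-en-2-yl)-1,3-benzodioxol-4-yl]-2-oxoethoxy}-4-(methoxymethoxy)benzaldehyde
Conditions: K2CO3, KI (10 mol%), acetone, rt
Reagents that add atoms: none
Why: Williamson etherification of the phenoxide with the activated α-haloketone (halide exchange in the flask by iodide), run with a weak base at room temperature so that the product does not go on to aldol closure.

Step 8
Reactants: 14 2-{2-[7-methoxy-2,2-dimethyl-6-(2-methylbut-3-en-2-yl)-1,3-benzodioxol-4-yl]-2-oxoethoxy}-4-(methoxymethoxy)benzaldehyde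
Product: 16 racemic 3-hydroxy-7-(methoxymethoxy)-3-[7-methoxy-2,2-dimethyl-6-(2-methylbut-3-en-2-yl)-1,3-benzodioxol-4-yl]chroman-4-one, via Breslow enaminol 15 (not isolated)
Conditions: 2-phenyl-6,7-dihydro-5H-pyrrolo[2,1-c][1,2,4]triazol-2-ium tetrafluoroborate (15 mol%), DBU (12 mol%), THF (0.05 M), rt, argon
Reagents that add atoms: none
Why: DBU deprotonates the triazolium salt to the carbene, which adds to the aldehyde of 14; proton transfer gives Breslow enaminol 15, whose nucleophilic carbon (the future C-4) attacks the tethered ring B ketone carbon (the future C-3), and proton transfer with loss of the carbene releases α-ketol 16. The closest known reaction type is the N-heterocyclic carbene catalysed intramolecular crossed aldehyde–ketone benzoin that turns 2-(2-aryl-2-oxoethoxy)benzaldehydes into 3-hydroxychroman-4-ones. Ring C closes in a 6-exo-trig mode, and its size is fixed by the two-atom O-1–C-2 tether. The new carbinol centre C-3 should form racemic, because the catalyst is achiral and nothing in the substrate distinguishes the ketone faces, and no control is needed since step 9 removes this centre. The step needs the aldehyde as donor and the ketone as acceptor, which is secured because only the aldehyde has the formyl hydrogen needed to form the enaminol, while intermolecular aldehyde–aldehyde benzoin is reversible and is disfavoured at this dilution. Keeping DBU below the triazolium loading leaves little free base, which guards against aldol closure of the O–CH2–CO methylene onto the aldehyde.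

Step 9
Reactants: 16 racemic 3-hydroxy-7-(methoxymethoxy)-3-[7-methoxy-2,2-dimethyl-6-(2-methylbut-3-en-2-yl)-1,3-benzodioxol-4-yl]chroman-4-one
Product: 18 7-(methoxymethoxy)-3-[7-methoxy-2,2-dimethyl-6-(2-methylbut-3-en-2-yl)-1,3-benzodioxol-4-yl]-4H-chromen-4-one, via sulfamate ester 17 (not isolated)
Conditions: Burgess reagent (methyl N-(triethylammoniosulfonyl)carbamate, 2 equiv), THF, 60 °C
Reagents that add atoms: none
Why: Burgess dehydration, in which the tertiary alcohol is sulfamoylated and undergoes syn elimination with a C-2 hydrogen, the only β-hydrogens present, to give the conjugated chromone under neutral conditions that spare the MOM ether, the acetonide and the terminal alkene.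

Step 10
Reactants: 18 7-(methoxymethoxy)-3-[7-methoxy-2,2-dimethyl-6-(2-methylbut-3-en-2-yl)-1,3-benzodioxol-4-yl]-4H-chromen-4-one
Product: 20 3-[2,3-dihydroxy-4-methoxy-5-(2-methylbut-3-en-2-yl)phenyl]-7-hydroxy-4H-chromen-4-one (target), via 7-hydroxy acetonide 19 (not isolated)
Conditions: 3 M HCl (aq)–THF (1:2), 55 °C, argon
Reagents that add atoms: none
Why: Acid hydrolysis of the MOM acetal (expected to go first) and then of the catechol isopropylidene ketal, while the aryl methyl ether, the chromone and the monosubstituted alkene are inert to dilute aqueous HCl and no phenol sits ortho to the 1,1-dimethylallyl group to cyclise onto it.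

**Compound list**
1 | pyrogallol (benzene-1,2,3-triol) | Oc1cccc(O)c1O | starting material
2 | 2,2-dimethyl-1,3-benzodioxol-4-ol | CC1(C)Oc2cccc(O)c2O1 | intermediate
3 | 1-bromo-3-methylbut-2-ene (prenyl bromide) | CC(C)=CCBr | starting material
4 | 2,2-dimethyl-4-[(3-methylbut-2-en-1-yl)oxy]-1,3-benzodioxole | CC(C)=CCOc1cccc2OC(C)(C)Oc12 | intermediate
5 | 2,2-dimethyl-5-(2-methylbut-3-en-2-yl)-1,3-benzodioxol-4(5H)-one (ortho-dienone, racemic at C-5) | C=CC(C)(C)C1C=CC2=C(OC(C)(C)O2)C1=O | intermediate (not isolated)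
6 | 2,2-dimethyl-5-(2-methylbut-3-en-2-yl)-1,3-benzodioxol-4-ol | C=CC(C)(C)c1ccc2OC(C)(C)Oc2c1O | intermediate
7 | 4-methoxy-2,2-dimethyl-5-(2-methylbut-3-en-2-yl)-1,3-benzodioxole | C=CC(C)(C)c1ccc2OC(C)(C)Oc2c1OC | intermediate
8 | 2-chloro-N-methoxy-N-methylacetamide | CON(C)C(=O)CCl | starting material
9 | [7-methoxy-2,2-dimethyl-6-(2-methylbut-3-en-2-yl)-1,3-benzodioxol-4-yl]lithium | [Li]c1cc(C(C)(C)C=C)c(OC)c2OC(C)(C)Oc12 | intermediate (not isolated)
10 | lithium 2-chloro-1-[methoxy(methyl)amino]-1-[7-methoxy-2,2-dimethyl-6-(2-methylbut-3-en-2-yl)-1,3-benzodioxol-4-yl]ethan-1-olate (racemic tetrahedral adduct) | [Li]OC(CCl)(N(C)OC)c1cc(C(C)(C)C=C)c(OC)c2OC(C)(C)Oc12 | intermediate (not isolated)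
11 | 2-chloro-1-[7-methoxy-2,2-dimethyl-6-(2-methylbut-3-en-2-yl)-1,3-benzodioxol-4-yl]ethan-1-one | O=C(CCl)c1cc(C(C)(C)C=C)c(OC)c2OC(C)(C)Oc12 | intermediate
12 | 2,4-dihydroxybenzaldehyde | O=Cc1ccc(O)cc1O | starting material
13 | 2-hydroxy-4-(methoxymethoxy)benzaldehyde | O=Cc1ccc(OCOC)cc1O | intermediate
14 | 2-{2-[7-methoxy-2,2-dimethyl-6-(2-methylbut-3-en-2-yl)-1,3-benzodioxol-4-yl]-2-oxoethoxy}-4-(methoxymethoxy)benzaldehyde | O=Cc1ccc(OCOC)cc1OCC(=O)c1cc(C(C)(C)C=C)c(OC)c2OC(C)(C)Oc12 | intermediate
15 | Breslow enaminol: 2-{2-[hydroxy(2-phenyl-6,7-dihydro-5H-pyrrolo[2,1-c][1,2,4]triazol-3(2H)-ylidene)methyl]-5-(methoxymethoxy)phenoxy}-1-[7-methoxy-2,2-dimethyl-6-(2-methylbut-3-en-2-yl)-1,3-benzodioxol-4-yl]ethan-1-one (alkene geometry not defined) | OC(=C1N(c2ccccc2)N=C3CCCN13)c1ccc(OCOC)cc1OCC(=O)c1cc(C(C)(C)C=C)c(OC)c2OC(C)(C)Oc12 | intermediate (not isolated)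
16 | racemic 3-hydroxy-7-(methoxymethoxy)-3-[7-methoxy-2,2-dimethyl-6-(2-methylbut-3-en-2-yl)-1,3-benzodioxol-4-yl]chroman-4-one | O=C1c2ccc(OCOC)cc2OCC1(O)c1cc(C(C)(C)C=C)c(OC)c2OC(C)(C)Oc12 | intermediate
17 | triethylammonium salt of the racemic 3-O-[N-(methoxycarbonyl)sulfamoyl] derivative of 16 (sulfamate ester) | CC[NH+](CC)CC.COC(=O)[N-]S(=O)(=O)OC1(COc2cc(OCOC)ccc2C1=O)c1cc(C(C)(C)C=C)c(OC)c2OC(C)(C)Oc12 | intermediate (not isolated)
18 | 7-(methoxymethoxy)-3-[7-methoxy-2,2-dimethyl-6-(2-methylbut-3-en-2-yl)-1,3-benzodioxol-4-yl]-4H-chromen-4-one | O=c1c(-c2cc(C(C)(C)C=C)c(OC)c3OC(C)(C)Oc23)coc2cc(OCOC)ccc12 | intermediate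
19 | 7-hydroxy-3-[7-methoxy-2,2-dimethyl-6-(2-methylbut-3-en-2-yl)-1,3-benzodioxol-4-yl]-4H-chromen-4-one | O=c1c(-c2cc(C(C)(C)C=C)c(OC)c3OC(C)(C)Oc23)coc2cc(O)ccc12 | intermediate (not isolated)
20 | 3-[2,3-dihydroxy-4-methoxy-5-(2-methylbut-3-en-2-yl)phenyl]-7-hydroxy-4H-chromen-4-one | C=CC(C)(C)c1cc(-c2coc3cc(O)ccc3c2=O)c(O)c(O)c1OC | target

**Step count**
Total steps: 10.
Longest linear sequence: 9 steps (steps 1–5 and 7–10 from pyrogallol); step 6 is a one-step side branch.

**Steps most likely to fail**

1. Step 8 (key step). The Breslow intermediate may add only slowly to the electron-rich, ortho-oxygenated ring B ketone. Base-mediated aldol condensation of the O–CH2–CO methylene onto the aldehyde (closure to a 2-aroylbenzofuran), or intermolecular aldehyde self-benzoin, could then consume the substrate.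
Fallback, from 7 back to 18: the C-3–C-1' bond would be made by Suzuki–Miyaura coupling on a preformed chromone.
 - Arene 7 is lithiated as in step 5 (aryllithium 9) and quenched with 2-isopropoxy-4,4,5,5-tetramethyl-1,3,2-dioxaborolane to give 2-[7-methoxy-2,2-dimethyl-6-(2-methylbut-3-en-2-yl)-1,3-benzodioxol-4-yl]-4,4,5,5-tetramethyl-1,3,2-dioxaborolane F1.
 - In parallel, commercial 1-(2,4-dihydroxyphenyl)ethan-1-one is protected at O-4 (MOMCl, K2CO3, acetone) to give 1-[2-hydroxy-4-(methoxymethoxy)phenyl]ethan-1-one F2.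
 - F2 is condensed with N,N-dimethylformamide dimethyl acetal to give (E)-3-(dimethylamino)-1-[2-hydroxy-4-(methoxymethoxy)phenyl]prop-2-en-1-one F3.
 - F3 is closed with I2 and pyridine in CHCl3 to give 3-iodo-7-(methoxymethoxy)-4H-chromen-4-one F4.
 - Coupling of F1 with F4 (Pd(PPh3)4, a zerovalent palladium complex, Na2CO3, DME–H2O, 80 °C) should give 18, and the route continues with step 10.

2. Step 7. Under the carbonate base the newly formed aryloxymethyl ketone may undergo intramolecular aldol condensation onto the ortho aldehyde before it can be isolated.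
Fallback, from 13 back to 14: the aldehyde would be carried through the etherification in reduced form.
 - Reduction of 13 (NaBH4, MeOH, 0 °C) gives 2-(hydroxymethyl)-5-(methoxymethoxy)phenol F5.
 - The phenol of F5 is alkylated with chloroketone 11 (K2CO3, KI, acetone, rt) to give 2-[2-(hydroxymethyl)-5-(methoxymethoxy)phenoxy]-1-[7-methoxy-2,2-dimethyl-6-(2-methylbut-3-en-2-yl)-1,3-benzodioxol-4-yl]ethan-1-one F6.
 - Oxidation of the benzylic alcohol with MnO2 in CH2Cl2 at rt, with no base present, should give 14.

3. Step 3. At 190 °C the first-formed ortho product may react further, by abnormal Claisen rearrangement or by closure of the phenol onto the alkene. Some allyl migration through the oxygen-bearing ortho carbon to the para position is also possible.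
Fallback, from 4 back to 6: the rearrangement would be run with capture of the phenol as it forms.
 - Heating 4 with acetic anhydride and NaOAc in N,N-diethylaniline should give 2,2-dimethyl-5-(2-methylbut-3-en-2-yl)-1,3-benzodioxol-4-yl acetate F7, in which the masked phenol can no longer take part in these follow-up reactions.
 - Methanolysis of F7 (K2CO3, MeOH, rt) then gives 6, and the route continues with step 4.

**Further compounds**
F1 | step 8 | 2-[7-methoxy-2,2-dimethyl-6-(2-methylbut-3-en-2-yl)-1,3-benzodioxol-4-yl]-4,4,5,5-tetramethyl-1,3,2-dioxaborolane | C=CC(C)(C)c1cc(B2OC(C)(C)C(C)(C)O2)c2OC(C)(C)Oc2c1OC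
F2 | step 8 | 1-[2-hydroxy-4-(methoxymethoxy)phenyl]ethan-1-one | CC(=O)c1ccc(OCOC)cc1O
F3 | step 8 | (E)-3-(dimethylamino)-1-[2-hydroxy-4-(methoxymethoxy)phenyl]prop-2-en-1-one | CN(C)/C=C/C(=O)c1ccc(OCOC)cc1O
F4 | step 8 | 3-iodo-7-(methoxymethoxy)-4H-chromen-4-one | O=c1c(I)coc2cc(OCOC)ccc12
F5 | step 7 | 2-(hydroxymethyl)-5-(methoxymethoxy)phenol | OCc1ccc(OCOC)cc1O
F6 | step 7 | 2-[2-(hydroxymethyl)-5-(methoxymethoxy)phenoxy]-1-[7-methoxy-2,2-dimethyl-6-(2-methylbut-3-en-2-yl)-1,3-benzodioxol-4-yl]ethan-1-one | OCc1ccc(OCOC)cc1OCC(=O)c1cc(C(C)(C)C=C)c(OC)c2OC(C)(C)Oc12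
F7 | step 3 | 2,2-dimethyl-5-(2-methylbut-3-en-2-yl)-1,3-benzodioxol-4-yl acetate | C=CC(C)(C)c1ccc2OC(C)(C)Oc2c1OC(C)=O
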